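## Structural features

The target (C32H32O8) carries two identical 5,7-dimethoxycoumarin-8-yl groups (Ar) on a C10 hydrocarbon core, and that core holds the only sp3 stereocentres. The core is a cyclohexene (ring C: C1H–Ar, C2H=C3(CH3), C4H2, C5H2, C6). C6 is an all-carbon quaternary centre bearing CH3 and a (Z)-CαH=CβH–Ar styryl arm. C1 and C6 are adjacent and both R, with the C1 aryl group cis to the styryl arm and trans to the C6 methyl group. Each Ar is bound through its C8, between the 7-OMe group and the lactone oxygen, so C1–Ar, Cβ–Ar and above all C1–C6 are crowded bonds. The fragile points are the coumarin lactones with their C3=C4 bonds (hard nucleophiles, hydride, copper hydride, light), the contra-thermodynamic Z-styrene (acid, Pd–H, light) and the doubly activated C1–H. The real difficulty is to make C1–C6 with relative and absolute control in a ring that offers a catalyst no heteroatom to hold; the formal Diels–Alder-dimer structure invites a cycloaddition of two unactivated dienes that gives none of this control. The key step exploits the array Cα–C6–C1–C2=C3. Read with Cα as a formyl carbon, it is a γ,δ-unsaturated aldehyde (a Claisen retron), and because C3 and C6 are also tied by the C4–C5 bridge of ring C, the retron folds back into a 2-styryl-3,4-dihydro-2H-pyran with a single C3–O stereocentre.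

## Logic of the disconnections

**12 to 11.** No skeletal bond is cut; Cα=Cβ is traced back to Cα≡Cβ. The Z geometry between a quaternary carbon and a di-ortho-substituted arene is the less stable one, and syn delivery of hydrogen to a linear precursor writes it most safely. The gain is one stereo-element fewer and a rod-like, sterically relaxed link. The forward reduction must stop at the alkene and ignore C2=C3 and both coumarin C3=C4 bonds.

**11 to 10 + 2.** The cut is Cβ–C8 of the styryl-arm coumarin. An sp–sp2 coupling tolerates ortho substituents well, and the arene arrives as the same building block that serves a second time earlier in the route. The gain is a convergent halving of the molecule. The forward step must couple a hindered iodide with an alkyne on a quaternary carbon without harming the lactones.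

**10 to 9.** The cut is Cα≡Cβ, which removes Cβ. This uncovers a formyl group on C6 and with it the Claisen retron. The gain is one carbon less and a carbonyl handle. The forward step is a one-carbon homologation of a neopentyl, non-enolisable aldehyde under conditions mild enough for a coumarin.

**9 to 8 (key).** C1–C6 is cut and the formyl oxygen is reconnected to C3. In one sentence, a boat-locked [3,3] shift of 8 gives 9. The cut removes the most hindered bond, the carbocycle, both carbon stereocentres and the position of C2=C3 in a single operation. What remains is an oxacycle with one C–O stereocentre and one E alkene. The forward step must be concerted, because ionisation of the C3–O bond would erase the only stereocentre.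

**8 to 7 + 2.** The cut is C1–C8 of the ring-bound coumarin. A vinyl group on a fully substituted carbon can lose only the benzylic hydrogen after arylation, so the E geometry that the key step needs is built in. The gain is a second use of 2 and a C9 partner. The forward step must arylate the monosubstituted alkene and not the trisubstituted enol ether.

**7 to 6.** The cut is C1=C2, which removes C1. It leads back to an aldehyde on the quaternary C3. The gain is a one-carbon simplification to a C8 unit. The forward step is a methylenation of a non-enolisable aldehyde under basic conditions.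

**6 to 5, 4 and 3.** No C–C bond is cut; this is a redox detour through the primary alcohol that serves the resolution. 3 already holds C2, C3, C4, C5, C6, Cα and both methyl groups, eight of the ten core carbons, in the right connectivity. The gain is a commercial C8 starting material. The forward step must separate enantiomers that differ at a quaternary carbon, on cheap material at the start of the route.

**2 to 1.** The cut is C8–I. The arene is nucleophilic enough for direct halogenation. The gain is a commercial coumarin. The forward step must select C8 over C6 and C3.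

## Other disconnections considered

Alternative 1: This is the first idea that comes to mind. It cuts C1–C6 and C4–C5 (retro-Diels–Alder), and forward it is a thermal cross [4+2] in which the E-diene A1 is the 4π partner and the isopropenyl bond of the Z-diene A2 is the 2π partner, giving 12 directly. Both partners are unactivated hydrocarbon dienes of the same kind, so nothing assigns them their roles. A1 can equally add to itself to give the E-styryl isomer A3, and A2 is expected to drift towards A1 at the temperature required. The dienophile carries no Lewis-basic group near the reacting bond, so a chiral catalyst has nothing to bind and the product can only be racemic, with endo/exo selectivity left to chance. The chosen plan fixes the roles, the geometry and the absolute configuration by connectivity.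

Alternative 2: The same two bonds are cut, but the dienophile is replaced by methacrolein. Forward, a chiral Lewis acid (oxazaborolidinium type) would catalyse the Diels–Alder reaction of A1 with methacrolein to give 9. α-Substituted enals tend to react through the exo transition state, which would favour the trans adduct A4 over the cis-configured 9. The di-ortho-substituted aryl group is twisted and shields the C1 terminus of A1, the coumarin carbonyl competes for the Lewis acid, and the electron-rich diene is acid-labile. In the chosen plan the cis relation is not subject to an endo/exo contest, because only one transition-state topology exists. This alternative also keeps the bond set of the obvious route.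

Alternative 3: The cut is C1–Ar, a convergent union at a hindered bond. Forward, acid ionisation of the allylic alcohol A5 gives a C1–C2–C3 allyl cation that alkylates 1 (Friedel–Crafts allylation) to give 10. The quaternary centre of A5 would have to be made enantioselectively on its own in several steps. The cation has two termini, the facial bias rests only on the small difference between methyl and ethynyl, and 1 can react at C6 as well as C8. The two stereocentres would therefore be set in separate operations of uncertain selectivity, whereas the chosen plan derives both from one C–O centre.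

Key step: step 7

Assumption: in step 3 the lipase is taken to acylate the (S)-alcohol faster, so that 5 is the alcohol left over; with the opposite preference the ester fraction would be carried on after methanolysis.

## Steps

Step 1
Reactants: 1 5,7-dimethoxycoumarin (5,7-dimethoxy-2H-chromen-2-one)
Product: 2 8-iodo-5,7-dimethoxycoumarin
Conditions: NIS (1.05 equiv), CF3CO2H (0.3 equiv), MeCN, 0 °C to rt, dark
Reagents that add atoms: N-iodosuccinimide, O=C1CCC(=O)N1I
Why: Electrophilic aromatic iodination; C8 is activated by the ortho 7-OMe, the para 5-OMe and the ortho ring oxygen and is less crowded than C6, which lies between two freely rotating methoxy groups, so mono-iodination should go to C8. The electron-poor pyranone C3=C4 bond should not compete under these mildly acidic conditions.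

Step 2
Reactants: 3 (±)-2,5-dimethyl-3,4-dihydro-2H-pyran-2-carbaldehyde (methacrolein dimer)
Product: 4 (±)-(2,5-dimethyl-3,4-dihydro-2H-pyran-2-yl)methanol
Conditions: NaBH4 (0.3 equiv), MeOH, 0 °C
Reagents that add atoms: none
Why: Borohydride reduction of a non-enolisable aldehyde; the basic medium leaves the acid-labile enol ether untouched. The alcohol serves only as the handle for the resolution.

Step 3
Reactants: 4 (±)-(2,5-dimethyl-3,4-dihydro-2H-pyran-2-yl)methanol
Product: 5 [(2R)-2,5-dimethyl-3,4-dihydro-2H-pyran-2-yl]methanol
Conditions: immobilised Burkholderia cepacia lipase, vinyl acetate (0.7 equiv), MTBE, 30 °C, run beyond half conversion; separation on Et3N-deactivated SiO2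
Reagents that add atoms: none
Why: Lipase-catalysed kinetic resolution by irreversible transesterification, a type known for primary alcohols on a 2-methyl-substituted cyclic ether carbon (2-methylchroman-2-methanols). Running beyond half conversion should leave enantiopure alcohol even if the selectivity is only moderate. This sets the single stereocentre from which all others derive, and the neutral medium spares the enol ether.

Step 4
Reactants: 5 [(2R)-2,5-dimethyl-3,4-dihydro-2H-pyran-2-yl]methanol
Product: 6 (2R)-2,5-dimethyl-3,4-dihydro-2H-pyran-2-carbaldehyde
Conditions: (n-Pr4N)RuO4 (5 mol %), N-methylmorpholine N-oxide (1.5 equiv), 4 Å molecular sieves, CH2Cl2, rt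
Reagents that add atoms: none
Why: Ley–Griffith oxidation under neutral, anhydrous conditions should stop at the aldehyde and tolerate the enol ether. The stereocentre is quaternary and cannot epimerise.

Step 5
Reactants: 6 (2R)-2,5-dimethyl-3,4-dihydro-2H-pyran-2-carbaldehyde
Product: 7 (2R)-2-ethenyl-2,5-dimethyl-3,4-dihydro-2H-pyran
Conditions: Ph3PCH3Br (1.3 equiv), KOt-Bu (1.25 equiv), THF, 0 °C to rt
Reagents that add atoms: methyltriphenylphosphonium bromide, C[P+](c1ccccc1)(c1ccccc1)c1ccccc1.[Br-]
Why: Wittig methylenation with a non-stabilised ylide; the aldehyde has no α-hydrogen, so neither enolisation nor epimerisation is possible, and basic conditions suit the enol ether.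

Step 6
Reactants: 7 (2R)-2-ethenyl-2,5-dimethyl-3,4-dihydro-2H-pyran; 2 8-iodo-5,7-dimethoxycoumarin
Product: 8 8-{(E)-2-[(2R)-2,5-dimethyl-3,4-dihydro-2H-pyran-2-yl]ethenyl}-5,7-dimethoxycoumarin
Conditions: Pd(OAc)2 (5 mol %), n-Bu4NCl (1 equiv), NaHCO3 (2.5 equiv), DMF, 80 °C, degassed, dark; purification on Et3N-deactivated SiO2
Reagents that add atoms: none
Why: Mizoroki–Heck arylation of a monosubstituted alkene on a fully substituted carbinol carbon, the type known for tertiary allylic alcohols and ethers such as 2-methylbut-3-en-2-ol. The aryl group goes to the terminal carbon and only the benzylic hydrogen is available for syn β-hydride elimination, which should give the E alkene. The trisubstituted enol ether is too hindered to insert, and NaHCO3 keeps the medium free of acid.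

Step 7
Reactants: 8 8-{(E)-2-[(2R)-2,5-dimethyl-3,4-dihydro-2H-pyran-2-yl]ethenyl}-5,7-dimethoxycoumarin
Product: 9 (1S,2S)-2-(5,7-dimethoxy-2-oxo-2H-chromen-8-yl)-1,4-dimethylcyclohex-3-ene-1-carbaldehyde (aryl cis to CHO)
Conditions: toluene (0.02 M, degassed), 2,6-lutidine (0.1 equiv), BHT (cat.), base-washed sealed tube, 170 °C, dark
Reagents that add atoms: none
Why: Thermal Claisen rearrangement, a concerted suprafacial [3,3] shift of the allyl vinyl ether array C6=Cα–O–C3–C2=C1 (target numbering) in which C3–O breaks, C1–C6 forms and Cα becomes the formyl carbon; the closest known type is the thermal rearrangement of 2-alkenyl-3,4-dihydro-2H-pyrans to cyclohex-3-ene-1-carbaldehydes. Ring C closes as the pyran opens (six-membered oxacycle exchanged for six-membered carbocycle), and because the C4–C5 tether spans the 1,4-positions of the pericyclic array only a boat, bicyclo[2.2.2]octane-like transition state can be reached, since a chair would ask one C–C single bond to span more than 4 Å. The quaternary centre is controlled by the C3–O stereocentre: the styryl arm can reach only the enol ether face on which it stands, so the R configuration of 8 is handed over to C6 while C3 itself becomes sp2. The aryl-bearing centre is controlled by the alkene geometry: in the boat the E double bond places Ar on the side of the O–Cα bridge and H on the side of the C4–C5 bridge, which makes Ar cis to the formyl group and gives the spatial arrangement of (1R,6R)-12. The driving force is formation of the C=O bond, and the tertiary, cinnamyl-type C3–O bond with its donor aryl group loosens in the transition state, so less heat should be needed than for the unsubstituted parent system. The selectivity needed is that the concerted shift outruns heterolysis of C3–O to a tethered allyl cation/enolate pair (which would erase the only stereocentre and allow 1,3-recombination) and outruns retro-hetero-Diels–Alder cleavage; the apolar solvent, base-washed glass and amine scavenger suppress the first, and the temperature lies well below that of dihydropyran cycloreversion. The coumarin is a spectator at this temperature in the dark, and BHT guards the styrene against radical chemistry.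

Step 8
Reactants: 9 (1S,2S)-2-(5,7-dimethoxy-2-oxo-2H-chromen-8-yl)-1,4-dimethylcyclohex-3-ene-1-carbaldehyde
Product: 10 8-[(1R,6S)-6-ethynyl-3,6-dimethylcyclohex-2-en-1-yl]-5,7-dimethoxycoumarin
Conditions: dimethyl (1-diazo-2-oxopropyl)phosphonate (1.5 equiv), K2CO3 (2 equiv), MeOH–THF, 0 °C to rt; pH 5 buffer work-up
Reagents that add atoms: dimethyl (1-diazo-2-oxopropyl)phosphonate, COP(=O)(OC)C(=[N+]=[N-])C(C)=O
Why: Ohira–Bestmann variant of the Seyferth–Gilbert homologation, the mildest aldehyde-to-alkyne conversion. The aldehyde is non-enolisable, so the quaternary centre is safe, and K2CO3 is too weak to touch C1–H. A lactone opened reversibly by methoxide should close again on mildly acidic work-up, because the cinnamate stays Z.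

Step 9
Reactants: 10 8-[(1R,6S)-6-ethynyl-3,6-dimethylcyclohex-2-en-1-yl]-5,7-dimethoxycoumarin; 2 8-iodo-5,7-dimethoxycoumarin
Product: 11 8-[(1R,6S)-6-[(5,7-dimethoxy-2-oxo-2H-chromen-8-yl)ethynyl]-3,6-dimethylcyclohex-2-en-1-yl]-5,7-dimethoxycoumarin
Conditions: PdCl2(PPh3)2 (5 mol %), CuI (10 mol %), Et3N (3 equiv), DMF, 50 °C, degassed
Reagents that add atoms: none
Why: Sonogashira coupling; the linear copper acetylide meets little steric resistance from the two ortho substituents of the aryl iodide, and alkynes on fully substituted carbons are standard partners. The amine base and moderate temperature leave both stereocentres and the lactones intact.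

Step 10
Reactants: 11 8-[(1R,6S)-6-[(5,7-dimethoxy-2-oxo-2H-chromen-8-yl)ethynyl]-3,6-dimethylcyclohex-2-en-1-yl]-5,7-dimethoxycoumarin
Product: 12 8-[(1R,6R)-6-[(Z)-2-(5,7-dimethoxy-2-oxo-2H-chromen-8-yl)ethenyl]-3,6-dimethylcyclohex-2-en-1-yl]-5,7-dimethoxycoumarin (target)
Conditions: H2 (1 atm), Pd/CaCO3 poisoned with Pb(OAc)2 (Lindlar catalyst), quinoline, EtOAc, rt, dark, stopped after one equivalent of H2
Reagents that add atoms: none
Why: Lindlar semihydrogenation; syn delivery of two hydrogens from the poisoned palladium surface should give the Z alkene. The alkyne binds more strongly than the trisubstituted C2=C3 bond or the conjugated coumarin C3=C4 bonds. The descriptor at C6 changes from S to R only because the ligand priorities change.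

## Compound list

1 | 5,7-dimethoxycoumarin (citropten) | COc1cc(OC)c2ccc(=O)oc2c1 | starting material
2 | 8-iodo-5,7-dimethoxycoumarin | COc1cc(OC)c2ccc(=O)oc2c1I | intermediate
3 | (±)-2,5-dimethyl-3,4-dihydro-2H-pyran-2-carbaldehyde (methacrolein dimer, commercial, racemic) | CC1(C=O)CCC(C)=CO1 | starting material
4 | (±)-(2,5-dimethyl-3,4-dihydro-2H-pyran-2-yl)methanol | CC1(CO)CCC(C)=CO1 | intermediate
5 | [(2R)-2,5-dimethyl-3,4-dihydro-2H-pyran-2-yl]methanol | C[C@]1(CO)CCC(C)=CO1 | intermediate
6 | (2R)-2,5-dimethyl-3,4-dihydro-2H-pyran-2-carbaldehyde | C[C@]1(C=O)CCC(C)=CO1 | intermediate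
7 | (2R)-2-ethenyl-2,5-dimethyl-3,4-dihydro-2H-pyran | C[C@]1(C=C)CCC(C)=CO1 | intermediate
8 | 8-{(E)-2-[(2R)-2,5-dimethyl-3,4-dihydro-2H-pyran-2-yl]ethenyl}-5,7-dimethoxycoumarin | C[C@]1(/C=C/c2c(OC)cc(OC)c3ccc(=O)oc23)CCC(C)=CO1 | intermediate
9 | (1S,2S)-2-(5,7-dimethoxy-2-oxo-2H-chromen-8-yl)-1,4-dimethylcyclohex-3-ene-1-carbaldehyde | O=C[C@@]1(C)CCC(C)=C[C@H]1c1c(OC)cc(OC)c2ccc(=O)oc12 | intermediate
10 | 8-[(1R,6S)-6-ethynyl-3,6-dimethylcyclohex-2-en-1-yl]-5,7-dimethoxycoumarin | C#C[C@@]1(C)CCC(C)=C[C@H]1c1c(OC)cc(OC)c2ccc(=O)oc12 | intermediate
11 | 8-[(1R,6S)-6-[(5,7-dimethoxy-2-oxo-2H-chromen-8-yl)ethynyl]-3,6-dimethylcyclohex-2-en-1-yl]-5,7-dimethoxycoumarin | COc1cc(OC)c2ccc(=O)oc2c1C#C[C@@]1(C)CCC(C)=C[C@H]1c1c(OC)cc(OC)c2ccc(=O)oc12 | intermediate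
12 | 8-[(1R,6R)-6-[(Z)-2-(5,7-dimethoxy-2-oxo-2H-chromen-8-yl)ethenyl]-3,6-dimethylcyclohex-2-en-1-yl]-5,7-dimethoxycoumarin | COc1cc(OC)c2ccc(=O)oc2c1/C=C\[C@@]1(C)CCC(C)=C[C@H]1c1c(OC)cc(OC)c2ccc(=O)oc12 | target

## Step count and least certain steps

Total step count: 10. Longest linear sequence: 9 (steps 2 to 10, from 3 to 12). Step 1 is a one-step branch whose product 2 enters twice.

**Step 7 (key step).** Heterolysis of the tertiary, cinnamyl-type C3–O bond may compete with the concerted shift. That would erode the chirality transfer, scramble the cis/trans relation or lead to 1,3-recombination. The crowded boat transition state may also demand temperatures at which cycloreversion sets in.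

The fallback raises the oxidation level so that the same boat-locked shift runs much colder, as an Ireland–Claisen ring contraction. It sets out from 7 (with 2) and comes back at 9.
- 7 is oxidised at the enol ether with NaOAc-buffered pyridinium chlorochromate, C5H5NH[CrO3Cl], to the vinyl lactone (6R)-6-ethenyl-3,6-dimethyloxan-2-one F1.
- A Heck reaction with 2 under the conditions of step 6 gives the styryl lactone F2.
- KHMDS and TBSCl in THF–toluene at −78 °C give the silyl ketene acetal F3. Its silyloxy donor should let the [3,3] shift proceed on warming to rt–60 °C, giving the silyl ester F4.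
- Mild aqueous work-up gives the carboxylic acid F5.
- EtSH, EDC and DMAP give the S-ethyl thioester F6, and a Fukuyama reduction (Et3SiH, Pd/C, acetone) returns 9.

**Step 3.** The enzyme may discriminate poorly between the methyl group and the ring CH2 at a quaternary centre that also bears oxygen, and the sense of its preference cannot be predicted.

The fallback replaces the kinetic discrimination by a physical separation of covalent diastereomers. It sets out from 4 and comes back at 5.
- 4 is esterified with (S)-2-methoxy-2-phenylacetic acid (DCC, DMAP, CH2Cl2) to the (2R)-pyranylmethyl (S)-O-methylmandelate F7 and its (2S)-pyranylmethyl diastereomer F8.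
- The two esters are separated by chromatography or crystallisation.
- K2CO3 in MeOH releases 5 from F7.

**Step 6.** β-Elimination of the enolate-type oxygen from the alkylpalladium intermediate may compete with β-hydride elimination. Insertion into the enol ether is also possible, and slow oxidative addition of the hindered iodide may end in precipitation of zerovalent palladium.

The fallback moves the metal to the alkene partner, so that no alkylpalladium species β to oxygen is formed. It sets out from 6 and comes back at 8.
- Ohira–Bestmann homologation of 6 gives the alkyne (2R)-2-ethynyl-2,5-dimethyl-3,4-dihydro-2H-pyran F9.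
- Hydroboration with pinacolborane and catalytic Cp2Zr(H)Cl gives the (E)-vinylboronate F10.
- Suzuki–Miyaura coupling with 2 (PdCl2(dppf), K3PO4, dioxane–water, 60 °C) gives 8 with retention of the E geometry.

**Step 10.** Hydrogen uptake at the shielded alkyne may be slow. Forcing the reaction invites over-reduction, saturation of a coumarin C3=C4 bond or Z-to-E isomerisation through Pd–H addition and elimination.

The fallback sets the Z geometry by olefination and keeps it in a stereoretentive coupling, and it also bypasses steps 8 and 9. It sets out from 9 (with 2) and comes back at 12.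
- Stork–Zhao olefination of 9 ((iodomethyl)triphenylphosphonium iodide, NaHMDS, THF–DMPU, −78 °C) gives the (Z)-vinyl iodide F11.
- 2 is converted with zinc dust and LiCl in THF into the arylzinc iodide F12.
- Negishi coupling of F11 with F12 (Pd2(dba)3, SPhos, THF, 40 °C) gives 12.

## Further compounds

F1 | step 7 | (6R)-6-ethenyl-3,6-dimethyloxan-2-one (C3 epimers) | C[C@]1(C=C)CCC(C)C(=O)O1
F2 | step 7 | (6R)-6-[(E)-2-(5,7-dimethoxy-2-oxo-2H-chromen-8-yl)ethenyl]-3,6-dimethyloxan-2-one (C3 epimers) | C[C@]1(/C=C/c2c(OC)cc(OC)c3ccc(=O)oc23)CCC(C)C(=O)O1
F3 | step 7 | 8-{(E)-2-[(2R)-6-(tert-butyldimethylsilyloxy)-2,5-dimethyl-3,4-dihydro-2H-pyran-2-yl]ethenyl}-5,7-dimethoxycoumarin | C[C@]1(/C=C/c2c(OC)cc(OC)c3ccc(=O)oc23)CCC(C)=C(O[Si](C)(C)C(C)(C)C)O1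
F4 | step 7 | tert-butyldimethylsilyl (1S,2S)-2-(5,7-dimethoxy-2-oxo-2H-chromen-8-yl)-1,4-dimethylcyclohex-3-ene-1-carboxylate | CC(C)(C)[Si](C)(C)OC(=O)[C@@]1(C)CCC(C)=C[C@H]1c1c(OC)cc(OC)c2ccc(=O)oc12
F5 | step 7 | (1S,2S)-2-(5,7-dimethoxy-2-oxo-2H-chromen-8-yl)-1,4-dimethylcyclohex-3-ene-1-carboxylic acid | OC(=O)[C@@]1(C)CCC(C)=C[C@H]1c1c(OC)cc(OC)c2ccc(=O)oc12
F6 | step 7 | S-ethyl (1S,2S)-2-(5,7-dimethoxy-2-oxo-2H-chromen-8-yl)-1,4-dimethylcyclohex-3-ene-1-carbothioate | CCSC(=O)[C@@]1(C)CCC(C)=C[C@H]1c1c(OC)cc(OC)c2ccc(=O)oc12
F7 | step 3 | [(2R)-2,5-dimethyl-3,4-dihydro-2H-pyran-2-yl]methyl (2S)-2-methoxy-2-phenylacetate | C[C@]1(COC(=O)[C@@H](OC)c2ccccc2)CCC(C)=CO1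
F8 | step 3 | [(2S)-2,5-dimethyl-3,4-dihydro-2H-pyran-2-yl]methyl (2S)-2-methoxy-2-phenylacetate | C[C@@]1(COC(=O)[C@@H](OC)c2ccccc2)CCC(C)=CO1
F9 | step 6 | (2R)-2-ethynyl-2,5-dimethyl-3,4-dihydro-2H-pyran | C[C@]1(C#C)CCC(C)=CO1
F10 | step 6 | 2-{(E)-2-[(2R)-2,5-dimethyl-3,4-dihydro-2H-pyran-2-yl]ethenyl}-4,4,5,5-tetramethyl-1,3,2-dioxaborolane | C[C@]1(/C=C/B2OC(C)(C)C(C)(C)O2)CCC(C)=CO1
F11 | step 10 | 8-[(1R,6S)-6-[(Z)-2-iodoethenyl]-3,6-dimethylcyclohex-2-en-1-yl]-5,7-dimethoxycoumarin | I/C=C\[C@@]1(C)CCC(C)=C[C@H]1c1c(OC)cc(OC)c2ccc(=O)oc12
F12 | step 10 | (5,7-dimethoxy-2-oxo-2H-chromen-8-yl)zinc iodide | COc1cc(OC)c2ccc(=O)oc2c1[Zn]I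
A1 | alternative 1 | 5,7-dimethoxy-8-[(1E)-3-methylbuta-1,3-dien-1-yl]coumarin | C=C(C)/C=C/c1c(OC)cc(OC)c2ccc(=O)oc12
A2 | alternative 1 | 5,7-dimethoxy-8-[(1Z)-3-methylbuta-1,3-dien-1-yl]coumarin | C=C(C)/C=C\c1c(OC)cc(OC)c2ccc(=O)oc12
A3 | alternative 1 | E-styryl isomer of 12 (would form as the racemate, one enantiomer drawn) | COc1cc(OC)c2ccc(=O)oc2c1/C=C/[C@@]1(C)CCC(C)=C[C@H]1c1c(OC)cc(OC)c2ccc(=O)oc12
A4 | alternative 2 | (1R,2S)-2-(5,7-dimethoxy-2-oxo-2H-chromen-8-yl)-1,4-dimethylcyclohex-3-ene-1-carbaldehyde (aryl trans to CHO, exo adduct) | O=C[C@]1(C)CCC(C)=C[C@H]1c1c(OC)cc(OC)c2ccc(=O)oc12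
A5 | alternative 3 | (4S)-4-ethynyl-1,4-dimethylcyclohex-2-en-1-ol (either C1 epimer) | C#C[C@@]1(C)CCC(C)(O)C=C1
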